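**Retrosynthetic overview**
- Ustusoic acid B ← C11 ester cleavage, C12 oxidation and C6 acylation with (2E,4E,6E)-octatrienoic acid ← a 6β,9α-dihydroxy-drim-7-en-11-oate (drimane numbering throughout).
- Ring A is closed last, at C1=C2, by ring-closing metathesis between a C10 vinyl group and an allyl arm on C4, then hydrogenation; these two groups are trans on ring B.
- Ring B and all four stereocentres (C5, C6, C9, C10) come from one Diels–Alder union of a 4-(silyloxymethyl)-3-hydroxy-2-pyranone (C6–C7–C8–C9, C11, C12) with an (E)-2-methyl-2-enal (C10=C5, C1, C15, C4 arm), forming C5–C6 and C9–C10.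
- Enabling feature: on ring B the C6 oxygen and the C9 carboxyl carbon C11 are 1,4-cis across the C7=C8 double bond, so O–C11(=O) is a latent lactone bridge and ring B is the carbocycle of a 2-oxabicyclo[2.2.2]oct-5-en-3-one whose four sp3 carbons are the four stereocentres; the trans C1/C4 relation is the E geometry of the enal.
- Order of ring formation: pyranone ring (Z-iodoallyl alcohol + diethyl oxalate) → ring B as bridged lactone (key step) → lactone opened → ring A.

Key step: step 4

Remark: drimane numbering (C1–C10 ring carbons, C11 carboxyl, C12 formyl carbon, C13–C15 methyls) is used for all intermediates, and the four starting materials are taken as catalogue compounds.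

**Step 1**
Reactants: 1 2,2-dimethylpent-4-enal; 2 2-(triphenyl-λ5-phosphanylidene)propanal
Product: 3 (E)-2,4,4-trimethylhepta-2,6-dienal
Conditions: toluene, 110 °C
Reagents that add atoms: none
Why: Wittig olefination with a stabilised ylide on an aldehyde that cannot enolise should give the E enal, with the formyl group trans to the tert-alkyl branch.

**Step 2**
Reactants: 4 4-[(tert-butyldimethylsilyl)oxy]but-2-yn-1-ol
Product: 5 (Z)-4-[(tert-butyldimethylsilyl)oxy]-3-iodobut-2-en-1-ol
Conditions: NaAlH2(OCH2CH2OMe)2, THF, 0 °C; then I2, −78 → 0 °C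
Reagents that add atoms: iodine, [I][I]
Why: hydroxyl-directed trans-hydroalumination of the propargylic alcohol places aluminium on the distal carbon, and iododealumination with retention should give the Z vinyl iodide (iodine cis to CH2OH).

**Step 3**
Reactants: 5 (Z)-4-[(tert-butyldimethylsilyl)oxy]-3-iodobut-2-en-1-ol
Product: 7 4-{[(tert-butyldimethylsilyl)oxy]methyl}-3-hydroxy-2H-pyran-2-one, via pyran-2,3-dione 6 (not isolated)
Conditions: t-BuLi (3.1 equiv), Et2O, −78 °C; added to (CO2Et)2 (3 equiv), −78 → 0 °C; AcOH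
Reagents that add atoms: diethyl oxalate, CCOC(=O)C(=O)OCC
Why: iodine–lithium exchange on the lithium alkoxide gives a vinyllithium that is acylated by the oxalate, the cis alkoxide then lactonises, and the released ethoxide isomerises the dione by γ-deprotonation to the aromatic 3-oxidopyranone, which is protonated on work-up.

**Step 4**
Reactants: 3 (E)-2,4,4-trimethylhepta-2,6-dienal; 7 4-{[(tert-butyldimethylsilyl)oxy]methyl}-3-hydroxy-2H-pyran-2-one
Product: 8 (1R,4R,7S,8S)-5-{[(tert-butyldimethylsilyl)oxy]methyl}-4-hydroxy-8-methyl-7-(2-methylpent-4-en-2-yl)-3-oxo-2-oxabicyclo[2.2.2]oct-5-ene-8-carbaldehyde (formyl endo, syn to C5=C6; methyl and side chain exo, syn to the lactone bridge; bicycle C1, C4, C7, C8 = drimane C6, C9, C5, C10)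
Conditions: 9-O-benzylcupreidine or 9-O-benzylcupreine (20 mol%, whichever series gives (1R,4R,7S,8S)-8), EtOAc (1 M), 12 kbar, 25 °C
Reagents that add atoms: none
Why: Proposed new method: the quinuclidine nitrogen of the catalyst deprotonates the acidic 3-hydroxyl of 7 to an ion-paired 3-oxidopyranone, a HOMO-raised diene whose unsubstituted C6 terminus adds to the β-carbon of the hydrogen-bonded enal 3 while the developing enolate carbon closes on the oxido-bearing carbon (asynchronous [4+2], vinylogous Michael then aldol in the limit), so that C5–C6 and C9–C10 form in one event; the closest known reaction type is the amine-base-catalysed Diels–Alder reaction of 3-hydroxy-2-pyranones with enones, acrylates and maleimides, which has not been shown for an α-methyl β-tert-alkyl enal. Both new six-membered rings of the bicycle, the carbocycle C5–C6–C7–C8–C9–C10 (ring B) and the ring through the C11–O lactone bridge, are closed by this single suprafacial intermolecular cycloaddition. The cis relation of C6–O and C9–C11 is fixed by the lactone bridge, and the trans relation of C1 and C4 (10β-methyl, 5α-H) is transferred stereospecifically from the E geometry of 3. The relation of C5/C10 to C6/C9 follows from the endo position of the formyl group, reinforced because the tert-alkyl branch, trans to the formyl group, must then lie exo and away from the diene. The absolute sense is set by the cinchona catalyst, which shields one face of the ion-paired diene, the two pseudo-enantiomeric ethers shielding opposite faces, so the catalyst series is to be confirmed on the first adduct. The step needs C6 of the diene on the enal β-carbon, which the oxido group (nucleophilic vinylogous C6) and the formyl group (electrophilic β-carbon) both secure, while high pressure offsets the congestion at the forming C9–C10 bond and the low temperature avoids loss of CO2 from 8.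

**Step 5**
Reactants: 8 (bridged lactone aldehyde)
Product: 9 (1R,4S,7S,8S)-5-{[(tert-butyldimethylsilyl)oxy]methyl}-8-ethenyl-4-hydroxy-8-methyl-7-(2-methylpent-4-en-2-yl)-2-oxabicyclo[2.2.2]oct-5-en-3-one
Conditions: Ph3PCH3Br (3.0 equiv), KN(SiMe3)2 (2.8 equiv), THF, 0 °C; then 8, −78 → 0 °C
Reagents that add atoms: methyltriphenylphosphonium bromide, C[P+](c1ccccc1)(c1ccccc1)c1ccccc1.[Br-]
Why: Wittig methylenation of the neopentyl aldehyde, with the base kept below the phosphonium salt so that no free strong base can trigger retro-aldol cleavage of the β-hydroxy aldehyde, should give the vinyl group without touching a stereocentre.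

**Step 6**
Reactants: 9 (bridged lactone diene)
Product: 10 4-methoxybenzyl (1S,4R,5S,6S)-2-{[(tert-butyldimethylsilyl)oxy]methyl}-6-ethenyl-1,4-dihydroxy-6-methyl-5-(2-methylpent-4-en-2-yl)cyclohex-2-ene-1-carboxylate (ring C1, C4, C5, C6 = drimane C9, C6, C5, C10)
Conditions: 4-methoxybenzyl alcohol (5 equiv), NaH (0.2 equiv), THF, 0 → 25 °C
Reagents that add atoms: 4-methoxybenzyl alcohol, COc1ccc(CO)cc1
Why: alkoxide-catalysed transesterification by acyl–oxygen cleavage should open the strained bridged lactone to the 4-methoxybenzyl ester and the 6β allylic alcohol with retention at C6 and C9, which frees ring B to take the half-chair needed for closure of ring A.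

**Step 7**
Reactants: 10 (cyclohexene diene ester)
Product: 11 4-methoxybenzyl (5S,6R,9S,10S)-12-[(tert-butyldimethylsilyl)oxy]-6,9-dihydroxydrima-1,7-dien-11-oate (6β-OH, 9α-OH, 5α-H, 10β-Me)
Conditions: second-generation Grubbs catalyst (H2IMes)(PCy3)Cl2Ru=CHPh (5 mol%), CH2Cl2, 40 °C
Reagents that add atoms: none
Why: ring-closing metathesis of the two terminal alkenes, held trans-diequatorial on ring B by the bulky tert-alkyl arm, should close ring A as a trans-fused cyclohexene with loss of ethene, the trisubstituted C7=C8 alkene taking no part.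

**Step 8**
Reactants: 11 (drima-1,7-diene ester)
Product: 12 4-methoxybenzyl (5S,6R,9S,10S)-12-[(tert-butyldimethylsilyl)oxy]-6,9-dihydroxydrim-7-en-11-oate
Conditions: H2 (1 atm), RhCl(PPh3)3 (10 mol%), benzene/EtOH, 25 °C
Reagents that add atoms: none
Why: homogeneous hydrogenation with Wilkinson's catalyst should reduce the cis-disubstituted C1=C2 alkene and leave the hindered trisubstituted C7=C8 alkene, the benzylic ester and the allylic C–O bonds untouched.

**Step 9**
Reactants: 12 (drim-7-ene diol ester); 13 (2E,4E,6E)-octa-2,4,6-trienoic acid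
Product: 14 4-methoxybenzyl (5S,6R,9S,10S)-12-[(tert-butyldimethylsilyl)oxy]-9-hydroxy-6-[(2E,4E,6E)-octa-2,4,6-trienoyloxy]drim-7-en-11-oate
Conditions: 2,4,6-trichlorobenzoyl chloride, Et3N, toluene, 25 °C; then 12, DMAP, 40 °C
Reagents that add atoms: none
Why: Yamaguchi esterification through the mixed anhydride should acylate the secondary 6β-hydroxyl only, the tertiary 9α-hydroxyl being unreactive, and C6 keeps its configuration because its C–O bond is not broken.

**Step 10**
Reactants: 14 (silyl ether triene ester)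
Product: 16 4-methoxybenzyl (5S,6R,9S,10S)-9-hydroxy-6-[(2E,4E,6E)-octa-2,4,6-trienoyloxy]-12-oxodrim-7-en-11-oate, via C12 allylic alcohol 15 (not isolated)
Conditions: HF·pyridine, pyridine, THF, 0 °C; then crude 15, Dess–Martin periodinane, pyridine, CH2Cl2, 0 °C
Reagents that add atoms: none
Why: buffered fluoride cleaves the primary allylic silyl ether, and immediate Dess–Martin oxidation of the unpurified alcohol should give the conjugated aldehyde before the hydroxyl can attack the hindered C11 ester, the tertiary alcohol and the triene ester being inert.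

**Step 11**
Reactants: 16 (aldehyde 4-methoxybenzyl ester)
Product: 17 Ustusoic acid B, (5S,6R,9S,10S)-9-hydroxy-6-[(2E,4E,6E)-octa-2,4,6-trienoyloxy]-12-oxodrim-7-en-11-oic acid
Conditions: TFA, anisole, CH2Cl2, 0 °C
Reagents that add atoms: none
Why: acidolysis of the 4-methoxybenzyl ester by alkyl–oxygen cleavage, with the benzylic cation trapped by anisole, should free the hindered C11 acid without attack at any acyl carbon, so the trienoate, the enal and the four stereocentres are untouched.

**Compound list**
1 | 2,2-dimethylpent-4-enal | O=CC(C)(C)CC=C | starting material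
2 | 2-(triphenyl-λ5-phosphanylidene)propanal | CC(C=O)=P(c1ccccc1)(c1ccccc1)c1ccccc1 | starting material
3 | (E)-2,4,4-trimethylhepta-2,6-dienal | O=C/C(C)=C/C(C)(C)CC=C | intermediate
4 | 4-[(tert-butyldimethylsilyl)oxy]but-2-yn-1-ol | OCC#CCO[Si](C)(C)C(C)(C)C | starting material
5 | (Z)-4-[(tert-butyldimethylsilyl)oxy]-3-iodobut-2-en-1-ol | OC/C=C(\I)CO[Si](C)(C)C(C)(C)C | intermediate
6 | 4-{[(tert-butyldimethylsilyl)oxy]methyl}-6H-pyran-2,3-dione | O=C1OCC=C(CO[Si](C)(C)C(C)(C)C)C1=O | intermediate
7 | 4-{[(tert-butyldimethylsilyl)oxy]methyl}-3-hydroxy-2H-pyran-2-one | O=C1OC=CC(CO[Si](C)(C)C(C)(C)C)=C1O | intermediate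
8 | (1R,4R,7S,8S)-5-{[(tert-butyldimethylsilyl)oxy]methyl}-4-hydroxy-8-methyl-7-(2-methylpent-4-en-2-yl)-3-oxo-2-oxabicyclo[2.2.2]oct-5-ene-8-carbaldehyde | O=C1O[C@@H]2C=C(CO[Si](C)(C)C(C)(C)C)[C@@]1(O)[C@@](C)(C=O)[C@@H]2C(C)(C)CC=C | intermediate
9 | (1R,4S,7S,8S)-5-{[(tert-butyldimethylsilyl)oxy]methyl}-8-ethenyl-4-hydroxy-8-methyl-7-(2-methylpent-4-en-2-yl)-2-oxabicyclo[2.2.2]oct-5-en-3-one | O=C1O[C@@H]2C=C(CO[Si](C)(C)C(C)(C)C)[C@@]1(O)[C@@](C)(C=C)[C@@H]2C(C)(C)CC=C | intermediate
10 | 4-methoxybenzyl (1S,4R,5S,6S)-2-{[(tert-butyldimethylsilyl)oxy]methyl}-6-ethenyl-1,4-dihydroxy-6-methyl-5-(2-methylpent-4-en-2-yl)cyclohex-2-ene-1-carboxylate | O[C@@H]1C=C(CO[Si](C)(C)C(C)(C)C)[C@](O)(C(=O)OCc2ccc(OC)cc2)[C@@](C)(C=C)[C@@H]1C(C)(C)CC=C | intermediate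
11 | 4-methoxybenzyl (5S,6R,9S,10S)-12-[(tert-butyldimethylsilyl)oxy]-6,9-dihydroxydrima-1,7-dien-11-oate | O[C@@H]1C=C(CO[Si](C)(C)C(C)(C)C)[C@](O)(C(=O)OCc3ccc(OC)cc3)[C@@]2(C)C=CCC(C)(C)[C@H]12 | intermediate
12 | 4-methoxybenzyl (5S,6R,9S,10S)-12-[(tert-butyldimethylsilyl)oxy]-6,9-dihydroxydrim-7-en-11-oate | O[C@@H]1C=C(CO[Si](C)(C)C(C)(C)C)[C@](O)(C(=O)OCc3ccc(OC)cc3)[C@@]2(C)CCCC(C)(C)[C@H]12 | intermediate
13 | (2E,4E,6E)-octa-2,4,6-trienoic acid | C/C=C/C=C/C=C/C(=O)O | starting material
14 | 4-methoxybenzyl (5S,6R,9S,10S)-12-[(tert-butyldimethylsilyl)oxy]-9-hydroxy-6-[(2E,4E,6E)-octa-2,4,6-trienoyloxy]drim-7-en-11-oate | C/C=C/C=C/C=C/C(=O)O[C@@H]1C=C(CO[Si](C)(C)C(C)(C)C)[C@](O)(C(=O)OCc3ccc(OC)cc3)[C@@]2(C)CCCC(C)(C)[C@H]12 | intermediate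
15 | 4-methoxybenzyl (5S,6R,9S,10S)-9,12-dihydroxy-6-[(2E,4E,6E)-octa-2,4,6-trienoyloxy]drim-7-en-11-oate | C/C=C/C=C/C=C/C(=O)O[C@@H]1C=C(CO)[C@](O)(C(=O)OCc3ccc(OC)cc3)[C@@]2(C)CCCC(C)(C)[C@H]12 | intermediate
16 | 4-methoxybenzyl (5S,6R,9S,10S)-9-hydroxy-6-[(2E,4E,6E)-octa-2,4,6-trienoyloxy]-12-oxodrim-7-en-11-oate | C/C=C/C=C/C=C/C(=O)O[C@@H]1C=C(C=O)[C@](O)(C(=O)OCc3ccc(OC)cc3)[C@@]2(C)CCCC(C)(C)[C@H]12 | intermediate
17 | Ustusoic acid B, (5S,6R,9S,10S)-9-hydroxy-6-[(2E,4E,6E)-octa-2,4,6-trienoyloxy]-12-oxodrim-7-en-11-oic acid | C/C=C/C=C/C=C/C(=O)O[C@@H]1C=C(C=O)[C@](O)(C(=O)O)[C@@]2(C)CCCC(C)(C)[C@H]12 | target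

**Step count and risks**
Total step count: 11. Longest linear sequence: 10 steps (steps 2 to 11, from compound 4).

Steps most likely to fail:

1. Step 4 (Proposed new method). The union may stall because the C9–C10 bond joins two fully substituted carbons next to a neopentyl centre; the pyranone may instead be alkylated at oxygen or at C4, the adduct may revert, or endo and facial control may erode. Fallback (known reaction type, LUMO-lowering instead of HOMO-raising activation): setting out from 7, the hydroxyl is silylated (Me3SiCl, Et3N, CH2Cl2, 0 °C) to 4-{[(tert-butyldimethylsilyl)oxy]methyl}-3-[(trimethylsilyl)oxy]-2H-pyran-2-one F1, a 2-silyloxy diene. F1 is combined with 3 under catalysis by a chiral cationic oxazaborolidine ((S)-o-tolyl-CBS oxazaborolidine activated by HNTf2, CH2Cl2, −40 °C), a reaction type established for 2-methyl-2-enals with 2-silyloxy dienes, to give the O-trimethylsilyl ether of the adduct F2. Mild acid (AcOH/THF/H2O, 0 °C) removes only the tertiary trimethylsilyl ether, and the route is rejoined at 8.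

2. Step 3. The vinyllithium may add twice to the oxalate or lose silanolate by β-elimination, and the cis γ-hydroxy keto ester may cyclodehydrate to a furan if the mixture turns acidic before lactonisation is complete. Fallback (the lactone C–O bond is made first, the C–C bond second and intramolecularly): setting out from 5, O-acylation (ethyl chlorooxoacetate, pyridine, CH2Cl2, 0 °C) gives ethyl (Z)-4-[(tert-butyldimethylsilyl)oxy]-3-iodobut-2-en-1-yl oxalate F3. Iodine–magnesium exchange (i-PrMgCl·LiCl, THF, −40 °C) then triggers intramolecular acylation under ester-tolerant conditions, Et3N completes the isomerisation through 6, and the route is rejoined at 7.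

3. Step 10. The freed C12 hydroxyl may attack the C11 ester and close the five-membered 11,12-lactone before it is oxidised. Fallback (no free C12 hydroxyl at any point): setting out from 14, the silyl ether is converted directly (Ph3PBr2, CH2Cl2, 0 °C) into 4-methoxybenzyl (5S,6R,9S,10S)-12-bromo-9-hydroxy-6-[(2E,4E,6E)-octa-2,4,6-trienoyloxy]drim-7-en-11-oate F4. This allylic bromide is oxidised by an amine N-oxide (Me3NO, MeCN, 25 °C, Ganem-type oxidation), and the route is rejoined at 16.

**Further compounds**
F1 | step 4 | 4-{[(tert-butyldimethylsilyl)oxy]methyl}-3-[(trimethylsilyl)oxy]-2H-pyran-2-one | O=C1OC=CC(CO[Si](C)(C)C(C)(C)C)=C1O[Si](C)(C)C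
F2 | step 4 | (1R,4R,7S,8S)-5-{[(tert-butyldimethylsilyl)oxy]methyl}-8-methyl-7-(2-methylpent-4-en-2-yl)-3-oxo-4-[(trimethylsilyl)oxy]-2-oxabicyclo[2.2.2]oct-5-ene-8-carbaldehyde | O=C1O[C@@H]2C=C(CO[Si](C)(C)C(C)(C)C)[C@@]1(O[Si](C)(C)C)[C@@](C)(C=O)[C@@H]2C(C)(C)CC=C
F3 | step 3 | ethyl (Z)-4-[(tert-butyldimethylsilyl)oxy]-3-iodobut-2-en-1-yl oxalate | CCOC(=O)C(=O)OC/C=C(\I)CO[Si](C)(C)C(C)(C)C
F4 | step 10 | 4-methoxybenzyl (5S,6R,9S,10S)-12-bromo-9-hydroxy-6-[(2E,4E,6E)-octa-2,4,6-trienoyloxy]drim-7-en-11-oate | C/C=C/C=C/C=C/C(=O)O[C@@H]1C=C(CBr)[C@](O)(C(=O)OCc3ccc(OC)cc3)[C@@]2(C)CCCC(C)(C)[C@H]12
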